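Ring A is the only benzene ring that has to be built: it carries CO2Me at C1 between oxygens at C2 and C6 and a methyl at C4. That pattern is cut across C1–C6 and C4–C5 into a 3-methoxycarbonyl-4-acyloxy-6-methyl-2-pyrone (C1–C4) and the ethynyl ether of the ring B phenol (C5–C6), so the diaryl ether oxygen is already in place on an sp carbon. One inverse-demand [4+2] followed by loss of CO2 should then give the fully substituted, aromatic ring A and the hindered diaryl ether together. The precursors are pivaloyloxy pyrone 6 and aryl ethynyl ether 18, whose ring B bears the prenyl ether and a silyl-protected hydroxymethyl group.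

Key step: step 10

Remark on numbering: ring A is numbered from the ester-bearing carbon (C1; OH at C2, CH3 at C4, aryloxy at C6); ring B from the ether carbon (C1'; CH2OH at C2', OMe at C4', prenyloxy at C6').
Remark on structures: pyrone 6, ethynyl ether 18 and cycloadduct 20 map onto the target atom for atom and need no correction. The one gap is that 2-hydroxy-5-methoxybenzaldehyde has no oxygen at the future C6'; steps 3 and 4 supply it (if bromide 8 is purchased, step 3 falls away).
Remark on design: the dichlorovinyl ether is installed on the aldehyde (step 6), so a phenol never has to be told apart from a benzylic alcohol. In step 10 the ynol ether is added slowly to an excess of the cheaper pyrone.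

Step 1
Reactants: 1 dimethyl malonate; 2 2,2,6-trimethyl-4H-1,3-dioxin-4-one
Product: 5 methyl 4-hydroxy-6-methyl-2-oxo-2H-pyran-3-carboxylate, via acetylketene 3 (not isolated), via dimethyl 2-(3-oxobutanoyl)malonate 4 (not isolated)
Conditions: NaH (1.05 equiv), THF/PhMe, 0 °C to rt; then 2, 110 °C (acetone distilled off); aq. HCl
Reagents that add atoms: none
Why: Thermal retro-[4+2] of the dioxinone releases acetylketene, which C-acylates sodium dimethyl malonate, and the tricarbonyl enolate then lactonizes through the ketone enol oxygen onto a malonate ester with loss of methanol (acylketene acylation/lactonization, the dioxinone serving as a diketene equivalent).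

Step 2
Reactants: 5 methyl 4-hydroxy-6-methyl-2-oxo-2H-pyran-3-carboxylate
Product: 6 methyl 6-methyl-2-oxo-4-(pivaloyloxy)-2H-pyran-3-carboxylate
Conditions: PivCl, Et3N, CH2Cl2, 0 °C; used freshly prepared
Reagents that add atoms: pivaloyl chloride, CC(C)(C)C(=O)Cl
Why: O-acylation of the acidic vinylogous-acid hydroxyl gives the enol pivalate, whose bulk should resist later acyl transfer while the acyloxy group keeps the diene electron-poor.

Step 3
Reactants: 7 2-hydroxy-5-methoxybenzaldehyde
Product: 8 3-bromo-2-hydroxy-5-methoxybenzaldehyde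
Conditions: Br2, NaOAc, AcOH, rt
Reagents that add atoms: bromine, BrBr
Why: Electrophilic aromatic bromination should go to C3, the only free position ortho to the strongly activating phenol (the para position carries OMe), with acetate buffering the HBr.

Step 4
Reactants: 8 3-bromo-2-hydroxy-5-methoxybenzaldehyde
Product: 9 2,3-dihydroxy-5-methoxybenzaldehyde
Conditions: aq. NaOH, Cu powder (cat.), reflux, under argon; then HCl
Reagents that add atoms: sodium hydroxide, [Na+].[OH-]
Why: Copper-mediated Ullmann-type hydroxylation of an aryl bromide ortho to a phenoxide, the classical way from bromo-hydroxybenzaldehydes to catechol aldehydes, replaces Br by OH while the phenoxide form shields the formyl group from Cannizzaro chemistry.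

Step 5
Reactants: 9 2,3-dihydroxy-5-methoxybenzaldehyde
Product: 10 2-hydroxy-5-methoxy-3-(3-methylbut-2-enyloxy)benzaldehyde
Conditions: NaH (2.2 equiv), degassed DMSO, rt, N2; prenyl bromide (1.0 equiv); aq. HCl
Reagents that add atoms: prenyl bromide (1-bromo-3-methylbut-2-ene), CC(C)=CCBr
Why: In the dianion the C2 phenoxide is deactivated by conjugation with and chelation to the ortho formyl group, so one equivalent of halide should alkylate the more basic C3 phenoxide (regioselective Williamson etherification of a 2,3-dihydroxybenzaldehyde dianion).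

Step 6
Reactants: 10 2-hydroxy-5-methoxy-3-(3-methylbut-2-enyloxy)benzaldehyde; 11 trichloroethylene
Product: 13 2-[(E)-1,2-dichloroethenyloxy]-5-methoxy-3-(3-methylbut-2-enyloxy)benzaldehyde, via dichloroacetylene 12 (not isolated)
Conditions: K2CO3, DMF, 70 °C, N2 (12 kept in solution under inert gas throughout)
Reagents that add atoms: none
Why: Carbonate dehydrochlorinates trichloroethylene to dichloroacetylene, to which the phenoxide adds in anti fashion to give the (E)-dichlorovinyl ether (the standard aryl dichlorovinyl ether synthesis).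

Step 7
Reactants: 13 2-[(E)-1,2-dichloroethenyloxy]-5-methoxy-3-(3-methylbut-2-enyloxy)benzaldehyde
Product: 14 {2-[(E)-1,2-dichloroethenyloxy]-5-methoxy-3-(3-methylbut-2-enyloxy)phenyl}methanol
Conditions: NaBH4, MeOH, 0 °C
Reagents that add atoms: none
Why: Borohydride reduction of the aryl aldehyde is chemoselective and should leave the dichlorovinyl ether, the prenyl ether and the aryl ethers untouched.

Step 8
Reactants: 14 {2-[(E)-1,2-dichloroethenyloxy]-5-methoxy-3-(3-methylbut-2-enyloxy)phenyl}methanol
Product: 15 tert-butyl{2-[(E)-1,2-dichloroethenyloxy]-5-methoxy-3-(3-methylbut-2-enyloxy)benzyloxy}dimethylsilane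
Conditions: TBSCl, imidazole, DMF, rt
Reagents that add atoms: tert-butyldimethylsilyl chloride, CC(C)(C)[Si](C)(C)Cl
Why: Standard silylation of the single hydroxyl masks it against butyllithium and against later addition to the ynol ether or the pyrone.

Step 9
Reactants: 15 tert-butyl{2-[(E)-1,2-dichloroethenyloxy]-5-methoxy-3-(3-methylbut-2-enyloxy)benzyloxy}dimethylsilane
Product: 18 2-[(tert-butyldimethylsilyloxy)methyl]-4-methoxy-6-(3-methylbut-2-enyloxy)phenyl ethynyl ether, via chloroethynyl aryl ether 16 (not isolated), via lithium aryloxyacetylide 17 (not isolated)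
Conditions: n-BuLi (2.3 equiv), THF, −78 °C; MeOH, −78 °C; cold neutral work-up, kept as a PhMe solution and used at once
Reagents that add atoms: none
Why: Butyllithium dehydrochlorinates the dichlorovinyl ether to the chloroalkyne and then exchanges chlorine for lithium, and protonation of the acetylide gives the terminal ynol ether (dichlorovinyl ether route to alkynyl ethers), which as an aryl ether has no β-hydrogen for retro-ene ketene formation.

Step 10
Reactants: 6 methyl 6-methyl-2-oxo-4-(pivaloyloxy)-2H-pyran-3-carboxylate; 18 2-[(tert-butyldimethylsilyloxy)methyl]-4-methoxy-6-(3-methylbut-2-enyloxy)phenyl ethynyl ether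
Product: 20 methyl 2-{2-[(tert-butyldimethylsilyloxy)methyl]-4-methoxy-6-(3-methylbut-2-enyloxy)phenoxy}-4-methyl-6-(pivaloyloxy)benzoate, via bridged bicyclic lactone 19 (not isolated)
Conditions: 6 (1.5 equiv), PhMe, 4 Å MS, 90–100 °C; 18 added over 4 h; sealed vessel (−CO2)
Reagents that add atoms: none
Why: Proposed new method: the ynol ether (HOMO raised by the aryloxy oxygen, terminal CH nucleophilic) should add to pyrone 6 (LUMO lowered by the lactone carbonyl, the C3 ester and the acyloxy group) in a single, strongly asynchronous inverse-electron-demand [4+2] in which the alkyne CH bonds to pyrone C6 ahead of the aryloxy carbon bonding to C3. The resulting 2-oxabicyclo[2.2.2]octadienone 19 should then expel CO2 by retro-[4+2], so ring A emerges aromatic without an oxidant. The closest known reaction type is the cycloaddition/decarboxylation of 3-alkoxycarbonyl-2-pyrones with ketene acetals, enol ethers and ynamines to give salicylates and anilines; an aryl ethynyl ether has not served as the two-carbon partner. Ring A closes by intermolecular [4+2] annulation, two σ-bonds (benzoate C1–C6 and C4–C5) forming across the diene termini, after which the lactone bridge is excised. No stereocentre survives, the two bridgeheads of racemic 19 being transient. The selectivity needed is regiochemical (aryloxy carbon to the ester-bearing pyrone C3, CH to the methyl-bearing C6) and is secured by the matched polarization of the partners, while the hindered pivalate, the acid-free aprotic medium and the slow addition of 18 are meant to suppress acyl transfer, hydration and oligomerization.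

Step 11
Reactants: 20 methyl 2-{2-[(tert-butyldimethylsilyloxy)methyl]-4-methoxy-6-(3-methylbut-2-enyloxy)phenoxy}-4-methyl-6-(pivaloyloxy)benzoate
Product: 21 methyl 2-{2-[(tert-butyldimethylsilyloxy)methyl]-4-methoxy-6-(3-methylbut-2-enyloxy)phenoxy}-6-hydroxy-4-methylbenzoate
Conditions: K2CO3 (1.0 equiv), MeOH, rt; then AcOH (1.0 equiv)
Reagents that add atoms: none
Why: Methoxide transesterification of the aryl pivalate releases the hydrogen-bonded salicylate phenoxide, while the methyl ester only exchanges with itself and the silyl, prenyl and diaryl ethers are inert.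

Step 12
Reactants: 21 methyl 2-{2-[(tert-butyldimethylsilyloxy)methyl]-4-methoxy-6-(3-methylbut-2-enyloxy)phenoxy}-6-hydroxy-4-methylbenzoate
Product: 22 methyl 2-hydroxy-6-[2-(hydroxymethyl)-4-methoxy-6-(3-methylbut-2-enyloxy)phenoxy]-4-methylbenzoate
Conditions: TBAF, AcOH (1:1), THF, 0 °C to rt
Reagents that add atoms: none
Why: Fluoride-induced desilylation frees the primary benzylic alcohol, and the acetic acid buffer keeps the alkoxide from lactonizing onto the neighbouring methyl ester to an eight-membered ring.

Compound list
1 | dimethyl malonate | COC(=O)CC(=O)OC | starting material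
2 | 2,2,6-trimethyl-4H-1,3-dioxin-4-one | CC1=CC(=O)OC(C)(C)O1 | starting material
3 | acetylketene | CC(=O)C=C=O | intermediate (not isolated)
4 | dimethyl 2-(3-oxobutanoyl)malonate (sodium enolate in the flask) | COC(=O)C(C(=O)OC)C(=O)CC(C)=O | intermediate (not isolated)
5 | methyl 4-hydroxy-6-methyl-2-oxo-2H-pyran-3-carboxylate | COC(=O)C1=C(O)C=C(C)OC1=O | intermediate
6 | methyl 6-methyl-2-oxo-4-(pivaloyloxy)-2H-pyran-3-carboxylate | COC(=O)C1=C(OC(=O)C(C)(C)C)C=C(C)OC1=O | intermediate
7 | 2-hydroxy-5-methoxybenzaldehyde | COc1ccc(O)c(C=O)c1 | starting material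
8 | 3-bromo-2-hydroxy-5-methoxybenzaldehyde | COc1cc(Br)c(O)c(C=O)c1 | intermediate
9 | 2,3-dihydroxy-5-methoxybenzaldehyde | COc1cc(O)c(O)c(C=O)c1 | intermediate
10 | 2-hydroxy-5-methoxy-3-(3-methylbut-2-enyloxy)benzaldehyde | COc1cc(OCC=C(C)C)c(O)c(C=O)c1 | intermediate
11 | trichloroethylene | ClC=C(Cl)Cl | starting material
12 | dichloroacetylene | ClC#CCl | intermediate (not isolated)
13 | 2-[(E)-1,2-dichloroethenyloxy]-5-methoxy-3-(3-methylbut-2-enyloxy)benzaldehyde | COc1cc(OCC=C(C)C)c(O/C(Cl)=C\Cl)c(C=O)c1 | intermediate
14 | {2-[(E)-1,2-dichloroethenyloxy]-5-methoxy-3-(3-methylbut-2-enyloxy)phenyl}methanol | COc1cc(OCC=C(C)C)c(O/C(Cl)=C\Cl)c(CO)c1 | intermediate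
15 | tert-butyl{2-[(E)-1,2-dichloroethenyloxy]-5-methoxy-3-(3-methylbut-2-enyloxy)benzyloxy}dimethylsilane | COc1cc(OCC=C(C)C)c(O/C(Cl)=C\Cl)c(CO[Si](C)(C)C(C)(C)C)c1 | intermediate
16 | tert-butyl[2-(chloroethynyloxy)-5-methoxy-3-(3-methylbut-2-enyloxy)benzyloxy]dimethylsilane | COc1cc(OCC=C(C)C)c(OC#CCl)c(CO[Si](C)(C)C(C)(C)C)c1 | intermediate (not isolated)
17 | lithium 2-{2-[(tert-butyldimethylsilyloxy)methyl]-4-methoxy-6-(3-methylbut-2-enyloxy)phenoxy}acetylide | COc1cc(OCC=C(C)C)c(OC#C[Li])c(CO[Si](C)(C)C(C)(C)C)c1 | intermediate (not isolated)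
18 | 2-[(tert-butyldimethylsilyloxy)methyl]-4-methoxy-6-(3-methylbut-2-enyloxy)phenyl ethynyl ether | C#COc1c(CO[Si](C)(C)C(C)(C)C)cc(OC)cc1OCC=C(C)C | intermediate
19 | methyl 8-{2-[(tert-butyldimethylsilyloxy)methyl]-4-methoxy-6-(3-methylbut-2-enyloxy)phenoxy}-1-methyl-3-oxo-5-(pivaloyloxy)-2-oxabicyclo[2.2.2]octa-5,7-diene-4-carboxylate (racemic; the bicycle fixes the relative configuration of the two bridgeheads) | CC12OC(=O)C(C(=O)OC)(C(OC(=O)C(C)(C)C)=C1)C(Oc3c(CO[Si](C)(C)C(C)(C)C)cc(OC)cc3OCC=C(C)C)=C2 | intermediate (not isolated)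
20 | methyl 2-{2-[(tert-butyldimethylsilyloxy)methyl]-4-methoxy-6-(3-methylbut-2-enyloxy)phenoxy}-4-methyl-6-(pivaloyloxy)benzoate | COC(=O)c1c(OC(=O)C(C)(C)C)cc(C)cc1Oc1c(CO[Si](C)(C)C(C)(C)C)cc(OC)cc1OCC=C(C)C | intermediate
21 | methyl 2-{2-[(tert-butyldimethylsilyloxy)methyl]-4-methoxy-6-(3-methylbut-2-enyloxy)phenoxy}-6-hydroxy-4-methylbenzoate | COC(=O)c1c(O)cc(C)cc1Oc1c(CO[Si](C)(C)C(C)(C)C)cc(OC)cc1OCC=C(C)C | intermediate
22 | methyl 2-hydroxy-6-[2-(hydroxymethyl)-4-methoxy-6-(3-methylbut-2-enyloxy)phenoxy]-4-methylbenzoate (no stereocentres) | COC(=O)c1c(O)cc(C)cc1Oc1c(CO)cc(OC)cc1OCC=C(C)C | target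

Total step count: 12. Longest linear sequence: 10 steps (steps 3–12, from 2-hydroxy-5-methoxybenzaldehyde); the pyrone arm is 2 steps (steps 1–2).

Steps most likely to fail

1. Step 10 (Proposed new method). The ynol ether may oligomerize or be hydrated or acylated faster than it cycloadds. Its nucleophilic carbon may attack pyrone C4 or the pivalate carbonyl instead of C6. The C6 methyl may slow the first bond formation so much that prolonged heating starts Claisen rearrangement of the prenyl ether. The fallback closes the diaryl ether by nucleophilic aromatic substitution on a purchased ring A; it sets out from 10 and returns at 21.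
   - Aldehyde 10 is reduced (NaBH4, MeOH, 0 °C) to 2-(hydroxymethyl)-4-methoxy-6-(3-methylbut-2-enyloxy)phenol F1.
   - TBSCl/imidazole (1.05 equiv, CH2Cl2, 0 °C) silylates the primary alcohol ahead of the hindered phenol and gives 2-[(tert-butyldimethylsilyloxy)methyl]-4-methoxy-6-(3-methylbut-2-enyloxy)phenol F2.
   - Commercial 2,6-difluoro-4-methylbenzoic acid (Cc1cc(F)c(C(=O)O)c(F)c1) is esterified (MeI, K2CO3, DMF) to methyl 2,6-difluoro-4-methylbenzoate F3.
   - The phenoxide of F2 (Cs2CO3, DMSO, 80–90 °C) displaces one fluoride ortho to the ester and gives methyl 2-{2-[(tert-butyldimethylsilyloxy)methyl]-4-methoxy-6-(3-methylbut-2-enyloxy)phenoxy}-6-fluoro-4-methylbenzoate F4.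
   - The second fluoride is exchanged for hydroxyl with the sodium alkoxide of 2-(methylsulfonyl)ethanol (NaH, DMF, rt to 50 °C). This passes through methyl 2-{2-[(tert-butyldimethylsilyloxy)methyl]-4-methoxy-6-(3-methylbut-2-enyloxy)phenoxy}-4-methyl-6-[2-(methylsulfonyl)ethoxy]benzoate F5, which loses methyl vinyl sulfone by β-elimination and gives phenol 21, ready for step 12.

2. Step 9. The terminal ynol ether may be lost on protonation and work-up through acid-catalysed hydration to the aryl acetate or oligomerization on concentration. The fallback carries the alkyne in silyl-capped form; it sets out from 15 and returns at 18. Acetylide 17 is generated as before but quenched with Me3SiCl to give tert-butyl{5-methoxy-3-(3-methylbut-2-enyloxy)-2-[(trimethylsilyl)ethynyloxy]benzyloxy}dimethylsilane F6, which should tolerate chromatography and cold storage. K2CO3 in MeOH/THF at 0 °C removes only the alkynyl silyl group, and a simple basic extraction gives 18 directly before step 10.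

3. Step 4. The substitution may stall or turn into reductive debromination, and the electron-rich catechol aldehyde may degrade by oxidation in hot alkali. The fallback replaces direct hydroxylation by etherification and chelation-controlled dealkylation; it sets out from 8 and returns at 9. Copper-catalysed methoxylation (NaOMe, CuBr cat., DMF/MeOH, 110 °C) gives 2-hydroxy-3,5-dimethoxybenzaldehyde F7. AlCl3/pyridine (CH2Cl2, reflux; aq. HCl) then cleaves only the methyl ether next to the free phenol, through a five-membered aluminium catecholate, and gives 9.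

Further compounds
F1 | step 10 | 2-(hydroxymethyl)-4-methoxy-6-(3-methylbut-2-enyloxy)phenol | COc1cc(CO)c(O)c(OCC=C(C)C)c1
F2 | step 10 | 2-[(tert-butyldimethylsilyloxy)methyl]-4-methoxy-6-(3-methylbut-2-enyloxy)phenol | COc1cc(CO[Si](C)(C)C(C)(C)C)c(O)c(OCC=C(C)C)c1
F3 | step 10 | methyl 2,6-difluoro-4-methylbenzoate | COC(=O)c1c(F)cc(C)cc1F
F4 | step 10 | methyl 2-{2-[(tert-butyldimethylsilyloxy)methyl]-4-methoxy-6-(3-methylbut-2-enyloxy)phenoxy}-6-fluoro-4-methylbenzoate | COC(=O)c1c(F)cc(C)cc1Oc1c(CO[Si](C)(C)C(C)(C)C)cc(OC)cc1OCC=C(C)C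
F5 | step 10 | methyl 2-{2-[(tert-butyldimethylsilyloxy)methyl]-4-methoxy-6-(3-methylbut-2-enyloxy)phenoxy}-4-methyl-6-[2-(methylsulfonyl)ethoxy]benzoate | COC(=O)c1c(OCCS(C)(=O)=O)cc(C)cc1Oc1c(CO[Si](C)(C)C(C)(C)C)cc(OC)cc1OCC=C(C)C
F6 | step 9 | tert-butyl{5-methoxy-3-(3-methylbut-2-enyloxy)-2-[(trimethylsilyl)ethynyloxy]benzyloxy}dimethylsilane | C[Si](C)(C)C#COc1c(CO[Si](C)(C)C(C)(C)C)cc(OC)cc1OCC=C(C)C
F7 | step 4 | 2-hydroxy-3,5-dimethoxybenzaldehyde | COc1cc(OC)c(O)c(C=O)c1
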